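## The problem

The target is an isoflavan: a chroman carrying ring B at C3, with C3 (R) as its only stereocentre. Nothing else in the molecule is stereogenic, so C3 cannot be relayed from a neighbour and has to be set by a reagent or catalyst; once set it has no acidifying group next to it and should hold. Ring A carries three oxygens in a 1,3,5 pattern that must end up different: O1 in the heterocycle, a methyl ether at C5 and a free phenol at C7. Ring B carries OH (C2'), prenyl (C3') and OMe (C4') on adjacent carbons, with the prenyl group wedged between two oxygens, a position that is hard to reach selectively on a finished isoflavan. The prenyl double bond excludes hydrogenolysis, ozone, peracids and electrophilic halogen, an ortho-prenyl phenol closes to a 2,2-dimethylchroman in strong acid, and both rings are electron-rich, so the end game must be mild. The enabling feature is that the C5 and C7 oxygens are meta to each other with C6–H between them, and that the C4a–C8a bond is shared with the heterocycle. That bond can therefore pre-exist as the enol ether double bond of a 3,4-dihydro-2H-pyran, and C5–C8 can be supplied by a ketene and an oxygenated alkyne.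

## Retrosynthesis

**Target 37 back to phenol 34.** No skeletal bond is cut. The silyl ether at C7 of 36, the MOM acetal at O2' of 35 and the C5 methyl ether are removed in turn, giving chromanol 34. In 34 the only free hydroxyl is at C5, so methylation needs no selectivity, and the two unmasking steps are ordered so that acid meets a silylated ring A and the last step is neutral.

**Chromanol 34 to diazoketone 24 and siloxyalkyne 29.** Ring A is removed completely: C4a–C5, C5–C6 and C7–C8 are cut, and C8–C8a is traced to a Wolff shift. The neighbouring cuts (C4–C4a or O1–C8a to a preformed trioxygenated benzene) would need a ring with three different oxygen substituents and bond formation at a doubly ortho-substituted carbon. Here the C5 oxygen comes from the ketene carbonyl, the C7 oxygen from the alkyne and O1 is already in place. Precursor 24 holds ring B, one heterocycle and the stereocentre; 29 is a two-carbon unit. The forward reaction must deliver the meta relationship of the two new oxygens and tolerate the prenyl group.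

**Alkyne 29 to 28 and ethynyltrimethylsilane 25.** The O–C(sp) bond is traced to oxygenation of an acetylide. The trimethylsilyl group of 28 serves only to make the acetylide a monofunctional, easily handled species and is then removed.

**Diazoketone 24 to methyl ketone 21, phosphate 18 and lactone 16.** The diazo carbon is the methyl group of 21 (diazo transfer), and the acetyl group is attached at the lactone carbonyl carbon through ketene acetal phosphate 18 and stannane 19. Acylating diazomethane with the corresponding acid would cost two more steps and an activated acyl derivative next to an enol ether. Lactone 16 is a plain 5-aryl-δ-valerolactone.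

**Lactone 16 to bromohydrin 12 and dimethyl malonate 13.** The bond that becomes C4–C4a and the lactone acyl–oxygen bond are cut. A malonate supplies the two carbons and the carbonyl; the forward step is an SN2 reaction at a primary carbon that does not touch the stereocentre.

**Bromohydrin 12 to oxetane 10.** The C–Br bond is traced to opening of an achiral 3-aryloxetane, so the stereocentre arises by desymmetrisation. Auxiliary-based alkylation of an arylacetic acid would need more steps, and conjugate arylation of an unsaturated lactone places the aryl group one carbon away from where it is needed.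

**Oxetane 10 to boronic acid 8 and 3-iodooxetane 9; 8 to bromide 5; 5 to 2 and prenyl bromide 3; 2 to 2-bromo-5-methoxyphenol 1.** The C1'–C3 bond is cut to an alkyl–aryl coupling. The prenyl group is traced to metalation of the carbon between the two ring B oxygens, done before any other functionality is present. The bromine of 1 marks C1' from the start, so ring B needs no regiochemical decision later.

## Roads not taken

**Alternative 1:** The C3–C4 bond is cut after the 2'-oxygen has been tied to C4 as a benzylic ether.
- Forward: aryldiazoacetate A2 is decomposed by a chiral dirhodium tetracarboxylate catalyst. The carbene inserts into the benzylic ether C–H bond and closes the cis-disubstituted dihydrobenzofuran A1, whose ester-bearing carbon is the future C3. Ester reduction, reductive cleavage of the temporary C4–O bond, pivalate removal and Mitsunobu closure of O1–C2 would follow.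
- Merits: the stereocentre is made in the key step by a well-documented reaction class, and both rings are bought as aromatics.
- Weak points: a prenyl group cannot pass through a carbene step (cyclopropanation, allylic insertion), so A1 lacks it and prenyl must be introduced late between O2' and the 4'-methoxy group. The insertion site is flanked by two ortho substituents of ring A. The temporary benzylic C–O bond must be cleaved reductively, the C4 stereocentre is built only to be destroyed, and ring A needs three different oxygen substituents.
- Comparison: in its asymmetric step this road is better precedented than the oxetane opening of step 5, and it is more convergent. The chosen plan sets against this a prenyl group fixed in step 2 and a ring A whose oxygens differ from the moment the ring exists.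

**Alternative 2:** The C3–C1' and C4–C4a bonds are cut together across a vinyl unit.
- Forward: aryllithium 6 is added to vinylboronic ester A4, and the boronate is coupled with ring A triflate A5 under a palladium catalyst bearing a chiral ferrocenyl bisphosphine. Ring B migrates from boron to the α-carbon and the ring A aryl group is joined to the β-carbon, giving secondary boronic ester A3. Matteson homologation, oxidation, desilylation and Mitsunobu closure would complete the chroman.
- Merits: the highest convergence and the shortest sequence of all four plans; the catalyst sets C3 while two skeletal bonds form, and boron sits where C2 must be attached.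
- Weak points: A5 is an electron-rich triflate with both ortho positions oxygenated, the migrating aryl group is ortho-substituted, and couplings of this type lose rate and selectivity with such partners and with halide left from bromine–lithium exchange. A5 needs a benzene ring with four different oxygen substituents, whose preparation returns much of the saving. The homologation is at a hindered benzylic boron centre.
- Comparison: in step economy and convergence this road is better. The chosen plan sets against it that no bond is made at a doubly ortho-substituted ring A carbon and no trioxygenated benzene has to be differentiated; the price is a longer linear sequence and a diazoketone.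

**Alternative 3:** Ring B is cut at C1'–C6' and C3'–C4' and carried as a cyclohexane-1,3-dione.
- Forward: the more substituted enolate of chromanylacetone A7 adds to methyl acrylate A8 and the methyl-side enolate closes on the ester, giving dione A6. C-Prenylation between the two carbonyls, dehydrogenation to the resorcinol and 4'-O-methylation would follow.
- Merits: prenylation at the uniquely nucleophilic carbon of a 1,3-dione solves its regiochemistry cleanly; only classical reagents are used and there is no photochemistry.
- Weak points: the key step does not address C3, so A7 needs its own asymmetric synthesis. The Michael addition must go through the enolate on the branched side. Aromatisation of a prenylated dione needs an oxidant or dehydrogenation catalyst in the presence of the prenyl alkene. The two ring B oxygens emerge alike and only O4' may be methylated.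
- Comparison: in simplicity and safety of reagents, and in the prenylation itself, this road is as good or better. The chosen plan sets against it oxygen patterns in both rings that are fixed by construction, no ring oxidation next to the prenyl group, and a stereocentre set by a catalytic step on the main line.

Key step: step 12

Remark on the chemistry: 2-bromo-5-methoxyphenol is taken as the commercial entry to ring B. The antipode of the squaramide catalyst in step 5 is the one that gives (R)-12; which antipode that is must be confirmed by correlation on the first run, and both are equally accessible. In the step lines, Ar stands for the 4-methoxy-2-(methoxymethoxy)-3-(3-methylbut-2-en-1-yl)phenyl group (ring B); full names are in the compound list.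

## Route

Step 1
Reactants: 1 2-bromo-5-methoxyphenol
Product: 2 1-bromo-4-methoxy-2-(methoxymethoxy)benzene
Conditions: MOMCl, iPr2NEt, CH2Cl2, 0 °C to rt
Reagents that add atoms: chloromethyl methyl ether COCCl
Why: O-alkylation of a phenol (MOM protection); the acetal survives every base used later and directs the metalation of step 2.

Step 2
Reactants: 2 1-bromo-4-methoxy-2-(methoxymethoxy)benzene; 3 1-bromo-3-methylbut-2-ene
Product: 5 1-bromo-4-methoxy-2-(methoxymethoxy)-3-(3-methylbut-2-en-1-yl)benzene, via aryllithium 4 (not isolated)
Conditions: LiN(iPr)2, THF, −78 °C; CuBr·SMe2 (10 mol%), prenyl bromide, −78 to 0 °C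
Reagents that add atoms: none
Why: Directed ortho-metalation: the C–H between OMOM and OMe is the most acidic, doubly coordinated site and a lithium amide removes it without bromine–lithium exchange; copper-catalysed allylic substitution at the primary carbon of prenyl bromide should then give the linear prenyl arene.

Step 3
Reactants: 5 1-bromo-4-methoxy-2-(methoxymethoxy)-3-(3-methylbut-2-en-1-yl)benzene
Product: 8 Ar-boronic acid, via aryllithium 6 (not isolated), via lithium borate 7 (not isolated)
Conditions: B(OiPr)3, n-BuLi, THF/toluene, −78 °C to rt; aq. NH4Cl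
Reagents that add atoms: triisopropyl borate CC(C)OB(OC(C)C)OC(C)C; water O
Why: Bromine–lithium exchange at −78 °C is much faster than deprotonation of the benzylic–allylic CH2, and the aryllithium is trapped by the borate already in the flask; neutral work-up keeps the acetal and limits protodeboronation.

Step 4
Reactants: 8 Ar-boronic acid; 9 3-iodooxetane
Product: 10 3-Ar-oxetane
Conditions: NiI2 (10 mol%), trans-2-aminocyclohexanol hydrochloride (10 mol%), NaN(SiMe3)2, i-PrOH, 80 °C
Reagents that add atoms: none
Why: Nickel-catalysed alkyl–aryl Suzuki–Miyaura coupling of an arylboronic acid with a secondary alkyl iodide, the standard entry to 3-aryloxetanes from 3-iodooxetane; alkene and acetal are inert to the alkoxide medium.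

Step 5
Reactants: 10 3-Ar-oxetane
Product: 12 (2R)-3-bromo-2-Ar-propan-1-ol, via silyl ether 11 (not isolated)
Conditions: Me3SiBr (1.2 equiv), chiral 2-arylpyrrolidine-derived squaramide (5 mol%), t-BuOMe, −78 °C; then MeOH, citric acid, 0 °C
Reagents that add atoms: bromotrimethylsilane C[Si](C)(C)Br
Why: Enantioselective desymmetrisation of a 3-substituted oxetane: the hydrogen-bond donor binds bromide, raises the Lewis acidity of the silyl bromide toward the oxetane oxygen and delivers bromide to one of the two enantiotopic CH2 groups, which should set the future C3 as R; low temperature and an ether solvent are what should spare the acetal and the alkene.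

Step 6
Reactants: 12 (2R)-3-bromo-2-Ar-propan-1-ol; 13 dimethyl malonate
Product: 16 (5R)-5-Ar-oxan-2-one, via hydroxy diester 14 (not isolated), via carbomethoxy lactone 15 (not isolated)
Conditions: NaH, dimethyl malonate (2.5 equiv), DMSO, 25 to 60 °C; then LiCl, H2O, 140 °C
Reagents that add atoms: none
Why: Malonic ester alkylation (SN2 at the primary bromide; in DMSO the malonate is deprotonated but the alcohol is not, which suppresses re-closure to the oxetane), lactonisation of the δ-hydroxy ester and Krapcho demethoxycarbonylation in one pot; the stereocentre is not a reacting carbon and bears no acidic hydrogen.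

Step 7
Reactants: 16 (5R)-5-Ar-oxan-2-one
Product: 18 (3R)-3-Ar-3,4-dihydro-2H-pyran-6-yl diphenyl phosphate, via potassium enolate 17 (not isolated)
Conditions: KN(SiMe3)2, (PhO)2P(O)Cl, HMPA, THF, −78 °C
Reagents that add atoms: diphenyl phosphorochloridate O=P(Cl)(Oc1ccccc1)Oc1ccccc1
Why: Kinetic enolisation of the δ-lactone and O-phosphorylation give the cyclic ketene acetal phosphate, a storable equivalent of the lactone enol triflate for palladium coupling.

Step 8
Reactants: 18 (3R)-3-Ar-3,4-dihydro-2H-pyran-6-yl diphenyl phosphate; 19 tributyl(1-ethoxyethenyl)stannane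
Product: 21 1-[(3R)-3-Ar-3,4-dihydro-2H-pyran-6-yl]ethan-1-one, via ethoxyvinyl diene 20 (not isolated)
Conditions: Pd(PPh3)4 (5 mol%), LiCl, THF, 65 °C; then 0.5 M aq. HCl, THF, 0 °C
Reagents that add atoms: water O
Why: Stille coupling of a ketene acetal phosphate (oxidative addition of the C–O bond to zerovalent palladium, assisted by LiCl) with an acetyl anion equivalent; brief dilute acid should hydrolyse the acyclic ethoxydiene at its terminal CH2, and the resulting 2-acyl enol ether is deactivated toward further hydrolysis.

Step 9
Reactants: 21 1-[(3R)-3-Ar-3,4-dihydro-2H-pyran-6-yl]ethan-1-one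
Product: 24 2-diazo-1-[(3R)-3-Ar-3,4-dihydro-2H-pyran-6-yl]ethan-1-one, via lithium enolate 22 (not isolated), via trifluoroacetyl ketone 23 (not isolated)
Conditions: LiN(SiMe3)2, THF, −78 °C; CF3CO2CH2CF3; aq. NH4Cl; then MsN3, Et3N, H2O, MeCN, 25 °C
Reagents that add atoms: methanesulfonyl azide CS(=O)(=O)N=[N+]=[N-]
Why: Detrifluoroacetylative diazo transfer (a deacylative Regitz transfer): Claisen trifluoroacetylation of the kinetic methyl enolate activates the methyl group, and azide transfer with loss of the trifluoroacetyl group gives the diazomethyl enone without exposing the enol ether double bond to diazomethane.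

Step 10
Reactants: 25 ethynyltrimethylsilane
Product: 28 triisopropyl{[(trimethylsilyl)ethynyl]oxy}silane, via lithium acetylide 26 (not isolated), via lithium ynolate 27 (not isolated)
Conditions: n-BuLi, THF, −78 °C; LiOOt-Bu (from t-BuOOH and LiN(SiMe3)2), −78 to 0 °C; iPr3SiOTf, −78 to 0 °C
Reagents that add atoms: tert-butyl hydroperoxide CC(C)(C)OO; triisopropylsilyl trifluoromethanesulfonate CC(C)[Si](OS(=O)(=O)C(F)(F)F)(C(C)C)C(C)C
Why: Oxenoid oxygen transfer from the lithium peroxide to the lithium acetylide gives the ynolate, and the bulky, hard silyl triflate should silylate it on oxygen; triisopropylsilyl ynol ethers are the members of this class that resist rearrangement to silylketenes.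

Step 11
Reactants: 28 triisopropyl{[(trimethylsilyl)ethynyl]oxy}silane
Product: 29 (ethynyloxy)triisopropylsilane
Conditions: K2CO3 (0.1 equiv), MeOH, 0 °C; pentane extraction
Reagents that add atoms: none
Why: Methoxide-catalysed protodesilylation of an alkynyl trimethylsilane; the small silyl group on sp carbon should leave much faster than the hindered triisopropylsilyl group on oxygen, and the basic medium keeps methanol from adding to the ynol ether.

Step 12
Reactants: 24 2-diazo-1-[(3R)-3-Ar-3,4-dihydro-2H-pyran-6-yl]ethan-1-one; 29 (ethynyloxy)triisopropylsilane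
Product: 34 (3R)-3-Ar-7-[(triisopropylsilyl)oxy]-3,4-dihydro-2H-chromen-5-ol, via vinylketene 30 (not isolated), via cyclobutenone 31 (not isolated), via dienylketene 32 (not isolated), via cyclohexadienone 33 (not isolated)
Conditions: hν (medium-pressure Hg lamp, Pyrex), 29 (2.5 equiv), ClCH2CH2Cl, 25 °C; then 80 °C
Reagents that add atoms: none
Why: Photolysis expels N2 and the dihydropyranyl group shifts to the carbene carbon (Wolff rearrangement, C8–C8a), giving vinylketene 30. Ketene 30 and the electron-rich alkyne 29 combine in a (2+2) cycloaddition in which the nucleophilic terminal carbon of the ynol ether bonds to the ketene carbonyl carbon (C5–C6) and the silyloxy carbon to the ketene α-carbon (C7–C8), giving cyclobutenone 31. Under light or heat 31 opens by a four-electron conrotatory electrocyclic cleavage to dienylketene 32. Ring A, the only ring formed, then closes by a six-electron disrotatory electrocyclisation between the ketene carbon and C5 of the dihydropyran (C5–C4a), and dienone 33 tautomerises to the phenol. The closest known reaction type is the Danheiser benzannulation in its diazoketone form with triisopropylsilyloxyalkynes, which gives resorcinol monosilyl ethers; heteroaryl diazomethyl ketones whose migrating carbon bears oxygen belong to the same class. No stereocentre is created: the sp3 carbons of 31 and 33 are transient and C3 lies in the saturated part of the heterocycle. The selectivity needed is regiochemical in the (2+2) step, secured by the polarisation of the ynol ether so that the silyloxy group lands meta to the new hydroxyl with C6–H between them. The ketene must also prefer the alkyne, used in excess and the best ketenophile present, over the prenyl and enol ether double bonds, and Pyrex-filtered light is chosen so that only the diazoketone absorbs.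

Step 13
Reactants: 34 (3R)-3-Ar-7-[(triisopropylsilyl)oxy]-3,4-dihydro-2H-chromen-5-ol
Product: 35 triisopropyl{[(3R)-5-methoxy-3-Ar-3,4-dihydro-2H-chromen-7-yl]oxy}silane
Conditions: MeI, K2CO3, acetone (anhydrous), 45 °C
Reagents that add atoms: iodomethane CI
Why: Williamson methylation of the only free phenol (C5–OH, the oxygen that came from the ketene carbonyl); anhydrous carbonate in acetone should leave the aryl triisopropylsilyl ether in place, so C7 stays masked.

Step 14
Reactants: 35 triisopropyl{[(3R)-5-methoxy-3-Ar-3,4-dihydro-2H-chromen-7-yl]oxy}silane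
Product: 36 3-methoxy-6-{(3R)-5-methoxy-7-[(triisopropylsilyl)oxy]-3,4-dihydro-2H-chromen-3-yl}-2-(3-methylbut-2-en-1-yl)phenol
Conditions: HCl (0.5 M), MeOH/THF, 25 °C
Reagents that add atoms: none
Why: Acid-catalysed acetal exchange removes MOM as dimethoxymethane; methanol traps the methoxymethyl cation, the aryl triisopropylsilyl ether should survive, and dilute acid at room temperature limits addition of the freed phenol to the prenyl group.

Step 15
Reactants: 36 3-methoxy-6-{(3R)-5-methoxy-7-[(triisopropylsilyl)oxy]-3,4-dihydro-2H-chromen-3-yl}-2-(3-methylbut-2-en-1-yl)phenol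
Product: 37 (3R)-3-[2-hydroxy-4-methoxy-3-(3-methylbut-2-en-1-yl)phenyl]-5-methoxy-3,4-dihydro-2H-chromen-7-ol
Conditions: Bu4NF, AcOH, THF, 0 °C
Reagents that add atoms: none
Why: Fluoride-induced cleavage of the aryl silyl ether; acetic acid buffers the phenoxide so that the electron-rich resorcinol ring is not exposed to base and air.

## Compound list

1 | 2-bromo-5-methoxyphenol | COc1ccc(Br)c(O)c1 | starting material
2 | 1-bromo-4-methoxy-2-(methoxymethoxy)benzene | COCOc1cc(OC)ccc1Br | intermediate
3 | 1-bromo-3-methylbut-2-ene (prenyl bromide) | CC(C)=CCBr | starting material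
4 | [3-bromo-6-methoxy-2-(methoxymethoxy)phenyl]lithium | [Li]c1c(OC)ccc(Br)c1OCOC | intermediate
5 | 1-bromo-4-methoxy-2-(methoxymethoxy)-3-(3-methylbut-2-en-1-yl)benzene | COCOc1c(Br)ccc(OC)c1CC=C(C)C | intermediate
6 | [4-methoxy-2-(methoxymethoxy)-3-(3-methylbut-2-en-1-yl)phenyl]lithium | [Li]c1ccc(OC)c(CC=C(C)C)c1OCOC | intermediate
7 | lithium triisopropoxy[4-methoxy-2-(methoxymethoxy)-3-(3-methylbut-2-en-1-yl)phenyl]borate | [Li+].CC(C)O[B-](OC(C)C)(OC(C)C)c1ccc(OC)c(CC=C(C)C)c1OCOC | intermediate
8 | [4-methoxy-2-(methoxymethoxy)-3-(3-methylbut-2-en-1-yl)phenyl]boronic acid | OB(O)c1ccc(OC)c(CC=C(C)C)c1OCOC | intermediate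
9 | 3-iodooxetane | IC1COC1 | starting material
10 | 3-[4-methoxy-2-(methoxymethoxy)-3-(3-methylbut-2-en-1-yl)phenyl]oxetane | C1OCC1c1ccc(OC)c(CC=C(C)C)c1OCOC | intermediate
11 | {(2R)-3-bromo-2-[4-methoxy-2-(methoxymethoxy)-3-(3-methylbut-2-en-1-yl)phenyl]propoxy}trimethylsilane | C[Si](C)(C)OC[C@H](CBr)c1ccc(OC)c(CC=C(C)C)c1OCOC | intermediate
12 | (2R)-3-bromo-2-[4-methoxy-2-(methoxymethoxy)-3-(3-methylbut-2-en-1-yl)phenyl]propan-1-ol | OC[C@H](CBr)c1ccc(OC)c(CC=C(C)C)c1OCOC | intermediate
13 | dimethyl malonate | COC(=O)CC(=O)OC | starting material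
14 | dimethyl 2-{(2R)-3-hydroxy-2-[4-methoxy-2-(methoxymethoxy)-3-(3-methylbut-2-en-1-yl)phenyl]propyl}propanedioate | COC(=O)C(C[C@H](c1ccc(OC)c(CC=C(C)C)c1OCOC)CO)C(=O)OC | intermediate
15 | methyl (5R)-5-[4-methoxy-2-(methoxymethoxy)-3-(3-methylbut-2-en-1-yl)phenyl]-2-oxooxane-3-carboxylate (both C3 epimers) | COC(=O)C1C[C@H](c2ccc(OC)c(CC=C(C)C)c2OCOC)COC1=O | intermediate
16 | (5R)-5-[4-methoxy-2-(methoxymethoxy)-3-(3-methylbut-2-en-1-yl)phenyl]oxan-2-one | O=C1CC[C@H](c2ccc(OC)c(CC=C(C)C)c2OCOC)CO1 | intermediate
17 | potassium (3R)-3-[4-methoxy-2-(methoxymethoxy)-3-(3-methylbut-2-en-1-yl)phenyl]-3,4-dihydro-2H-pyran-6-olate | [K+].[O-]C1=CC[C@H](c2ccc(OC)c(CC=C(C)C)c2OCOC)CO1 | intermediate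
18 | (3R)-3-[4-methoxy-2-(methoxymethoxy)-3-(3-methylbut-2-en-1-yl)phenyl]-3,4-dihydro-2H-pyran-6-yl diphenyl phosphate | O=P(Oc1ccccc1)(Oc1ccccc1)OC1=CC[C@H](c2ccc(OC)c(CC=C(C)C)c2OCOC)CO1 | intermediate
19 | tributyl(1-ethoxyethenyl)stannane | CCCC[Sn](CCCC)(CCCC)C(=C)OCC | starting material
20 | (3R)-6-(1-ethoxyethenyl)-3-[4-methoxy-2-(methoxymethoxy)-3-(3-methylbut-2-en-1-yl)phenyl]-3,4-dihydro-2H-pyran | CCOC(=C)C1=CC[C@H](c2ccc(OC)c(CC=C(C)C)c2OCOC)CO1 | intermediate
21 | 1-{(3R)-3-[4-methoxy-2-(methoxymethoxy)-3-(3-methylbut-2-en-1-yl)phenyl]-3,4-dihydro-2H-pyran-6-yl}ethan-1-one | CC(=O)C1=CC[C@H](c2ccc(OC)c(CC=C(C)C)c2OCOC)CO1 | intermediate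
22 | lithium 1-{(3R)-3-[4-methoxy-2-(methoxymethoxy)-3-(3-methylbut-2-en-1-yl)phenyl]-3,4-dihydro-2H-pyran-6-yl}ethen-1-olate | [Li+].[O-]C(=C)C1=CC[C@H](c2ccc(OC)c(CC=C(C)C)c2OCOC)CO1 | intermediate
23 | 4,4,4-trifluoro-1-{(3R)-3-[4-methoxy-2-(methoxymethoxy)-3-(3-methylbut-2-en-1-yl)phenyl]-3,4-dihydro-2H-pyran-6-yl}butane-1,3-dione | O=C(CC(=O)C(F)(F)F)C1=CC[C@H](c2ccc(OC)c(CC=C(C)C)c2OCOC)CO1 | intermediate
24 | 2-diazo-1-{(3R)-3-[4-methoxy-2-(methoxymethoxy)-3-(3-methylbut-2-en-1-yl)phenyl]-3,4-dihydro-2H-pyran-6-yl}ethan-1-one | [N-]=[N+]=CC(=O)C1=CC[C@H](c2ccc(OC)c(CC=C(C)C)c2OCOC)CO1 | intermediate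
25 | ethynyltrimethylsilane | C#C[Si](C)(C)C | starting material
26 | [(trimethylsilyl)ethynyl]lithium | [Li]C#C[Si](C)(C)C | intermediate
27 | lithium 2-(trimethylsilyl)ethyn-1-olate | [Li+].[O-]C#C[Si](C)(C)C | intermediate
28 | triisopropyl{[(trimethylsilyl)ethynyl]oxy}silane | CC(C)[Si](OC#C[Si](C)(C)C)(C(C)C)C(C)C | intermediate
29 | (ethynyloxy)triisopropylsilane | C#CO[Si](C(C)C)(C(C)C)C(C)C | intermediate
30 | 2-{(3R)-3-[4-methoxy-2-(methoxymethoxy)-3-(3-methylbut-2-en-1-yl)phenyl]-3,4-dihydro-2H-pyran-6-yl}ethen-1-one | O=C=CC1=CC[C@H](c2ccc(OC)c(CC=C(C)C)c2OCOC)CO1 | intermediate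
31 | 4-{(3R)-3-[4-methoxy-2-(methoxymethoxy)-3-(3-methylbut-2-en-1-yl)phenyl]-3,4-dihydro-2H-pyran-6-yl}-3-[(triisopropylsilyl)oxy]cyclobut-2-en-1-one (both C4 epimers) | O=C1C=C(O[Si](C(C)C)(C(C)C)C(C)C)C1C1=CC[C@H](c2ccc(OC)c(CC=C(C)C)c2OCOC)CO1 | intermediate
32 | 4-{(3R)-3-[4-methoxy-2-(methoxymethoxy)-3-(3-methylbut-2-en-1-yl)phenyl]-3,4-dihydro-2H-pyran-6-yl}-3-[(triisopropylsilyl)oxy]buta-1,3-dien-1-one | O=C=CC(O[Si](C(C)C)(C(C)C)C(C)C)=CC1=CC[C@H](c2ccc(OC)c(CC=C(C)C)c2OCOC)CO1 | intermediate
33 | (3R)-3-[4-methoxy-2-(methoxymethoxy)-3-(3-methylbut-2-en-1-yl)phenyl]-7-[(triisopropylsilyl)oxy]-2,3,4,4a-tetrahydro-5H-chromen-5-one (both C4a epimers) | O=C1C=C(O[Si](C(C)C)(C(C)C)C(C)C)C=C2C1C[C@H](c1ccc(OC)c(CC=C(C)C)c1OCOC)CO2 | intermediate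
34 | (3R)-3-[4-methoxy-2-(methoxymethoxy)-3-(3-methylbut-2-en-1-yl)phenyl]-7-[(triisopropylsilyl)oxy]-3,4-dihydro-2H-chromen-5-ol | Oc1cc(O[Si](C(C)C)(C(C)C)C(C)C)cc2c1C[C@H](c1ccc(OC)c(CC=C(C)C)c1OCOC)CO2 | intermediate
35 | triisopropyl({(3R)-5-methoxy-3-[4-methoxy-2-(methoxymethoxy)-3-(3-methylbut-2-en-1-yl)phenyl]-3,4-dihydro-2H-chromen-7-yl}oxy)silane | COc1cc(O[Si](C(C)C)(C(C)C)C(C)C)cc2c1C[C@H](c1ccc(OC)c(CC=C(C)C)c1OCOC)CO2 | intermediate
36 | 3-methoxy-6-{(3R)-5-methoxy-7-[(triisopropylsilyl)oxy]-3,4-dihydro-2H-chromen-3-yl}-2-(3-methylbut-2-en-1-yl)phenol | COc1cc(O[Si](C(C)C)(C(C)C)C(C)C)cc2c1C[C@H](c1ccc(OC)c(CC=C(C)C)c1O)CO2 | intermediate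
37 | (3R)-3-[2-hydroxy-4-methoxy-3-(3-methylbut-2-en-1-yl)phenyl]-5-methoxy-3,4-dihydro-2H-chromen-7-ol | COc1cc(O)cc2c1C[C@H](c1ccc(OC)c(CC=C(C)C)c1O)CO2 | target

## Step count and least certain steps

Total: 15 steps. Longest linear sequence: 13 steps (steps 1–9 and 12–15); steps 10 and 11 prepare the alkyne.

**Step 12 (key step).** Neither partner has been used in this annulation. The terminal siloxyalkyne may polymerise or photodecompose, and the alkoxy-substituted vinylketene may dimerise or add to the enol ether of a second molecule before it meets the alkyne. The supply of 29 is also exposed, because methanolysis of the O–Si bond can compete in step 11. The fallback sets out from 24 and uses the internal siloxyalkyne 28, which has no terminal C–H, is not volatile and belongs to the 2-substituted siloxyalkynes for which this annulation is established. Irradiation and heating as in step 12 should give (3R)-3-Ar-7-[(triisopropylsilyl)oxy]-6-(trimethylsilyl)-3,4-dihydro-2H-chromen-5-ol F1, with the trimethylsilyl group at C6. Methylation with MeI and K2CO3 in acetone should give the 5-methoxy compound F2. HCl in methanol should then remove the MOM group and, by ipso-protonation of the carbon flanked by two oxygens, the C6 silyl group in one operation. The fallback rejoins the route at 36 and makes step 11 unnecessary.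

**Step 5.** Several processes can erode the desymmetrisation: attack of the ortho acetal oxygen on the activated oxetane with loss of MOM, acetal cleavage by the silyl bromide, hydrobromination of the prenyl double bond by adventitious HBr, and an uncatalysed background opening that lowers enantioselectivity for an ortho-substituted aryl group. The fallback sets out from bromide 5. Palladium-catalysed arylation of diethyl malonate (Pd2(dba)3, P(t-Bu)3, K3PO4, toluene) should give diethyl 2-Ar-propanedioate F3, and LiAlH4 reduction the prochiral 2-Ar-propane-1,3-diol F4. Lipase-catalysed monoacetylation with vinyl acetate (or hydrolysis of the diacetate with the same enzyme, whichever gives the required antipode) should give (2S)-3-hydroxy-2-Ar-propyl acetate F5. Appel bromination (CBr4, PPh3) gives (2R)-3-bromo-2-Ar-propyl acetate F6, and methanolysis of the acetate (K2CO3, MeOH, 0 °C) rejoins the route at 12.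

**Step 4.** The electron-rich, ortho-alkoxy boronic acid may protodeboronate in hot basic isopropanol before a slow, sterically hindered transmetalation. The fallback sets out from bromide 5 and couples it directly with 3-iodooxetane 9 by nickel-catalysed reductive cross-electrophile coupling (NiI2, 4,4'-di-tert-butyl-2,2'-bipyridine, Zn, NaI, N,N-dimethylacetamide). It rejoins the route at 10, bypasses 8 and forms no compound outside the list (entry F0).

**Step 8.** The ring enol ether may be protonated during hydrolysis of the ethoxydiene, opening the heterocycle, and oxidative addition of the phosphate may be sluggish. The fallback sets out from 18. Palladium-catalysed methoxycarbonylation (Pd(OAc)2, PPh3, CO, MeOH, Et3N) should give methyl (3R)-3-Ar-3,4-dihydro-2H-pyran-6-carboxylate F7, and LiOH the carboxylic acid F8. Isobutyl chloroformate and N-methylmorpholine give the mixed carbonic anhydride F9, and acylation of diazomethane rejoins the route at 24, bypassing steps 8 and 9.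

**Step 14.** Acid may promote addition of the freed 2'-phenol to the prenyl double bond (closure to a 2,2-dimethylchroman) and attack of the methoxymethyl cation on ring A. The fallback sets out from 35. TMSOTf and 2,2'-bipyridyl in CH2Cl2 at 0 °C should convert the aryl MOM ether under non-protic conditions into the aryl trimethylsilyl ether, {6-[(3R)-5-methoxy-7-(triisopropylsilyloxy)chroman-3-yl]-3-methoxy-2-(3-methylbut-2-en-1-yl)phenoxy}trimethylsilane F10. Bu4NF buffered with AcOH then removes both silyl groups, and the fallback rejoins the route at 37 without passing through 36.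

## Further compounds

F1 | step 12 | (3R)-3-[4-methoxy-2-(methoxymethoxy)-3-(3-methylbut-2-en-1-yl)phenyl]-7-[(triisopropylsilyl)oxy]-6-(trimethylsilyl)-3,4-dihydro-2H-chromen-5-ol | Oc1c([Si](C)(C)C)c(O[Si](C(C)C)(C(C)C)C(C)C)cc2c1C[C@H](c1ccc(OC)c(CC=C(C)C)c1OCOC)CO2
F2 | step 12 | triisopropyl({(3R)-5-methoxy-3-[4-methoxy-2-(methoxymethoxy)-3-(3-methylbut-2-en-1-yl)phenyl]-6-(trimethylsilyl)-3,4-dihydro-2H-chromen-7-yl}oxy)silane | COc1c([Si](C)(C)C)c(O[Si](C(C)C)(C(C)C)C(C)C)cc2c1C[C@H](c1ccc(OC)c(CC=C(C)C)c1OCOC)CO2
F3 | step 5 | diethyl 2-[4-methoxy-2-(methoxymethoxy)-3-(3-methylbut-2-en-1-yl)phenyl]propanedioate | CCOC(=O)C(C(=O)OCC)c1ccc(OC)c(CC=C(C)C)c1OCOC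
F4 | step 5 | 2-[4-methoxy-2-(methoxymethoxy)-3-(3-methylbut-2-en-1-yl)phenyl]propane-1,3-diol | OCC(CO)c1ccc(OC)c(CC=C(C)C)c1OCOC
F5 | step 5 | (2S)-3-hydroxy-2-[4-methoxy-2-(methoxymethoxy)-3-(3-methylbut-2-en-1-yl)phenyl]propyl acetate | CC(=O)OC[C@H](CO)c1ccc(OC)c(CC=C(C)C)c1OCOC
F6 | step 5 | (2R)-3-bromo-2-[4-methoxy-2-(methoxymethoxy)-3-(3-methylbut-2-en-1-yl)phenyl]propyl acetate | CC(=O)OC[C@H](CBr)c1ccc(OC)c(CC=C(C)C)c1OCOC
F0 | step 4 | none | none
F7 | step 8 | methyl (3R)-3-[4-methoxy-2-(methoxymethoxy)-3-(3-methylbut-2-en-1-yl)phenyl]-3,4-dihydro-2H-pyran-6-carboxylate | COC(=O)C1=CC[C@H](c2ccc(OC)c(CC=C(C)C)c2OCOC)CO1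
F8 | step 8 | (3R)-3-[4-methoxy-2-(methoxymethoxy)-3-(3-methylbut-2-en-1-yl)phenyl]-3,4-dihydro-2H-pyran-6-carboxylic acid | OC(=O)C1=CC[C@H](c2ccc(OC)c(CC=C(C)C)c2OCOC)CO1
F9 | step 8 | (3R)-3-[4-methoxy-2-(methoxymethoxy)-3-(3-methylbut-2-en-1-yl)phenyl]-3,4-dihydro-2H-pyran-6-carboxylic isobutyl carbonic anhydride | CC(C)COC(=O)OC(=O)C1=CC[C@H](c2ccc(OC)c(CC=C(C)C)c2OCOC)CO1
F10 | step 14 | {6-[(3R)-5-methoxy-7-(triisopropylsilyloxy)-3,4-dihydro-2H-chromen-3-yl]-3-methoxy-2-(3-methylbut-2-en-1-yl)phenoxy}trimethylsilane | COc1cc(O[Si](C(C)C)(C(C)C)C(C)C)cc2c1C[C@H](c1ccc(OC)c(CC=C(C)C)c1O[Si](C)(C)C)CO2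
A1 | alternative 1 | methyl cis-6-methoxy-2-[2-methoxy-6-(pivaloyloxy)-4-(triisopropylsilyloxy)phenyl]-2,3-dihydrobenzofuran-3-carboxylate | COC(=O)[C@H]1c2ccc(OC)cc2O[C@H]1c1c(OC)cc(O[Si](C(C)C)(C(C)C)C(C)C)cc1OC(=O)C(C)(C)C
A2 | alternative 1 | methyl 2-diazo-2-(4-methoxy-2-{[2-methoxy-6-(pivaloyloxy)-4-(triisopropylsilyloxy)phenyl]methoxy}phenyl)acetate | COC(=O)C(=[N+]=[N-])c1ccc(OC)cc1OCc1c(OC)cc(O[Si](C(C)C)(C(C)C)C(C)C)cc1OC(=O)C(C)(C)C
A3 | alternative 2 | 2-{(1R)-2-[2-(tert-butyldimethylsilyloxy)-6-methoxy-4-(methoxymethoxy)phenyl]-1-[4-methoxy-2-(methoxymethoxy)-3-(3-methylbut-2-en-1-yl)phenyl]ethyl}-4,4,5,5-tetramethyl-1,3,2-dioxaborolane | COc1cc(OCOC)cc(O[Si](C)(C)C(C)(C)C)c1C[C@H](c1ccc(OC)c(CC=C(C)C)c1OCOC)B1OC(C)(C)C(C)(C)O1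
A4 | alternative 2 | 2-ethenyl-4,4,5,5-tetramethyl-1,3,2-dioxaborolane | C=CB1OC(C)(C)C(C)(C)O1
A5 | alternative 2 | 2-(tert-butyldimethylsilyloxy)-6-methoxy-4-(methoxymethoxy)phenyl trifluoromethanesulfonate | COc1cc(OCOC)cc(O[Si](C)(C)C(C)(C)C)c1OS(=O)(=O)C(F)(F)F
A6 | alternative 3 | 4-[(3R)-5-methoxy-7-(methoxymethoxy)-3,4-dihydro-2H-chromen-3-yl]cyclohexane-1,3-dione (epimers at the ring carbon) | O=C1CCC([C@@H]2COc3cc(OCOC)cc(OC)c3C2)C(=O)C1
A7 | alternative 3 | 1-[(3R)-5-methoxy-7-(methoxymethoxy)-3,4-dihydro-2H-chromen-3-yl]propan-2-one | CC(=O)C[C@@H]1COc2cc(OCOC)cc(OC)c2C1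
A8 | alternative 3 | methyl acrylate | C=CC(=O)OC
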